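## Structural features

The target is a labdane: a trans-fused decalin (ring A = C1–C5 and C10, ring B = C5–C10) with an exocyclic methylene (C17) on C8, a saturated chain C11–C15 on C9 that ends in a formate ester, and on C4 a methyl group (C18) next to a free carboxylic acid (C19). Four of the five stereocentres are contiguous (C4, C5, C10, C9). C4 and C10 are quaternary and 1,3-related across C5, and they hold C19 and C20 syn-axial on the β face; H5 and H9 are α, so the chain is equatorial. The fifth centre, C13, lies three bonds from the ring and cannot be relayed from the decalin, so it must come with the chain fragment. Fragile points are the formate (lost to mild base or nucleophiles), the 1,1-disubstituted C8=C17 alkene (migrates into the ring under acid), the hindered axial acid (hard to free from simple esters) and C9, which can be corrected only while C8 is a carbonyl. The real difficulty is absolute control of quaternary C10 and the transfer of that information to C5, C9 and C4. Ring B offers the opening: C8 is a masked carbonyl, C9 must accept a carbon nucleophile and C5 needs a neighbouring carbonyl (C6) to be corrected. Ring B with C20 therefore corresponds to a methoxy-methyl-p-benzoquinone, and C1–C4 with C19 to a five-carbon diene joined to it across C5=C10.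

## Logic of the disconnections

**28 ⇒ 27.** The formyl C–O bond at O15 is cut first because the formate is the most labile group and would survive no base, hydride or fluoride. This leaves a hydroxy acid. The forward step must formylate a primary alcohol next to a free, hindered acid.

**27 ⇒ 26.** The O15–Si bond is cut. A robust silyl ether on O15 lets the chain pass through organometallic, hydride, acid, hydrogenation and enolate chemistry. It must be removable by fluoride without touching the alkene or the acid.

**26 ⇒ 24 (through 25).** The C4–C18 bond is cut. Quaternary C4 becomes a tertiary carbon α to the acid, so its configuration no longer has to be carried through the synthesis. The forward alkylation must enolise a hindered centre and take the electrophile on the α face, away from syn-axial C20.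

**24 ⇒ 23 ⇒ 22.** C19 is returned to the alcohol level and the C8=C17 bond is cut to a C8 ketone. The ketone makes C9 correctable and is the direct outcome of the ring B chemistry. The methylenation must work on a hindered, enolisable ketone.

**22 ⇒ 19 (through 20 and 21).** A hydroxyl is put back on C9 (and the silyl group on O19). The α-ketol is the trace of a carbonyl addition, so the C9–C11 bond can be made by nucleophilic addition and not by alkylation of a hindered enolate. The forward step must cleave a tertiary C–O bond α to the ketone and protonate C9 on the α face.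

**19 ⇒ 18 ⇒ 16 (through 17).** The C6=C7 and C2=C3 alkenes are restored and the C8 carbonyl is transposed to C6 with an enol ether at C8. This reveals a vinylogous ester, the oxygen pattern of a methoxyquinone adduct. The forward sequence needs 1,2-reduction at C6 and hydrolysis with allylic transposition.

**16 ⇒ 7 + 13 (through 14 and 15).** The C9–C11 bond is cut. The molecule splits into a bicyclic enedione and a chain that carries C13, which makes the route convergent. The organometallic must add to C9 and not to C6, and must not enolise C5.

**13 ⇒ 12 ⇒ 11 ⇒ 10 ⇒ 9 ⇒ 8.** Functional group changes at the two chain ends lead back to a symmetrical anhydride. The only stereogenic operation is the differentiation of its two carbonyls, after which the ends must stay distinct (acid end to O15, ester end to C11).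

**7 ⇒ 6.** C5 is inverted. A cycloaddition can only give the cis fusion, so the trans fusion has to arise by equilibration α to C6. This requires the trans isomer to be the more stable one.

**6 ⇒ 2 + 5.** The C1–C10 and C4–C5 bonds are cut, which opens ring A. Two flat achiral partners remain. The methoxy group of 2 serves three ends: it deactivates the second alkene, becomes the C8 oxygen, and differentiates the two carbonyls. Compound 5 carries O19 as a silyl ether because that is a weak Lewis base and leaves the diene electron-rich; a dienoate would be too electron-poor and a free alcohol would bind the catalyst. The forward step must control site, orientation and face.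

**2 ⇒ 1 and 5 ⇒ 4 ⇒ 3.** Oxidation of a phenol with a free para position, and reduction then silylation of a dienoic acid, connect both partners to commercial materials.

## Other disconnections considered

**Alternative 1:** The cut is C10–C20. The angular methyl is traced to a bromomethyl(dimethyl)silyl ether on O19 of the bicyclic enone A1 (C8 ketone, C9=C10 alkene, chain on C9). Forward, Bu3SnH with AIBN would generate an α-silyl radical that closes a seven-membered siloxane onto C10, the enone β-carbon. The C9 radical is then reduced to give A2, and later C–Si and Si–O cleavage would release C20 as methyl and C19 as CH2OH.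
- In its favour: the tether reaches C10 only from the face of C19, so the syn relation of C19 and C20 is enforced by geometry. C4 is already quaternary, so no late enolate methylation is needed; on this point the alternative is better than the chosen plan. The C8 ketone and the equilibration of C9 are used as in the chosen plan, an equal point.
- Against it: the key step adds one carbon and closes no ring of the target. A1 already contains both rings, a tetrasubstituted enone and the centres C4, C5 and C13, so it needs its own enantioselective synthesis of comparable length. Seven-membered closure onto a fully substituted carbon is slow beside direct reduction of the radical, and it needs stoichiometric tin and an extra desilylation.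
- Comparison: on structure the chosen plan forms ring A, two C–C bonds and C10 in one step, against one C–C bond here. On mechanism a concerted, catalyst-controlled cycloaddition is easier to predict than a marginal 7-exo radical closure, though the tether gives the more secure C4/C10 relation. On step economy the alternative is longer.

**Alternative 2:** The cuts are C5–C6 and C9–C10. Ring B is traced to a [2+2] photocycloaddition of the ring A enone A3 (C1 ketone, C5=C10 alkene, C4 already quaternary) with the cyclobutene A4, giving the bicyclo[2.2.0]hexane A5. Desilylation and glycol cleavage of the C6–C9 bond would then open the six-carbon perimeter into ring B with carbonyls at C6 and C9.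
- In its favour: the two carbonyls arrive where the chosen plan has them, so the C5 correction and the C9 addition are equally available (an equal point). The alkene partner is symmetrical, so there is no orientation problem (better). C4 with its ester is present from the start (better).
- Against it: the adduct still has H5 cis to C20, so the same epimerisation is needed. The facial course at C10 depends on telling a methyl from a methoxycarbonyl group on C4, which is a weak bias. There is no oxygen at C8, so C17 needs a separate functionalisation that the methoxyquinone supplies for free. The C1 ketone must be removed afterwards. The photoaddition joins two fully substituted carbons (C9, C10) and is hindered.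
- Comparison: on structure both plans create the C6/C9 dione pattern, but only the chosen one brings C8 oxidised and sets C10 by a catalyst. On mechanism a photochemical step with substrate-controlled face selectivity is less predictable. On step economy the deoxygenation at C1 and the C8 functionalisation outweigh the saving at C4.

**Alternative 3:** The cut is the C5–C10 bond. The decalin opens to the ten-membered diene A6 (exocyclic methylene on C10, C4=C5 enoate, silyl ether on C8, chain on C9). Forward, Fe(acac)3 with PhSiH3 would transfer a hydrogen atom to C20, and the tertiary C10 radical would add across the ring to C5 of the enoate; reduction of the C4 radical gives A7.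
- In its favour: one bond closes both rings and creates C10 and C5 together, and a trans fusion can result directly, which would save the epimerisation (better on this point). The conditions are mild and tin-free. The chain and the C8 oxygen are already in place.
- Against it: A6 is a medium ring with two stereocentres, two differentiated alkenes and the chain, and is much harder to assemble than 2 and 5. The configurations at C10 and C5 depend on the conformation of a flexible ring, and simple reduction of the alkene competes. A7 still lacks C18, so the same enolate methylation at C4 is needed (an equal point). C8 must be desilylated and oxidised before methylenation, two operations that the chosen route does not need.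
- Comparison: on structure the alternative forms the central bond, the chosen plan the two bonds of ring A. On mechanism stepwise radical addition under conformational control is weaker than catalyst control for absolute configuration, but stronger for the ring fusion. On step economy the macrocycle synthesis makes it longer.

Key step: step 4

**Remarks on the chemistry (conventions and assumptions)**
- Labdane numbering is used; β is the face that carries C20. TBS = tert-butyldimethylsilyl, TBDPS = tert-butyldiphenylsilyl.
- Assumption: the cation from (R)-diphenylprolinol is taken to leave open the quinone face that leads to 6 as drawn; if the sense is opposite, the (S)-prolinol catalyst is used with no other change.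
- Assumption: (DHQ)2AQN is taken to give the (R)-hemiester 9; if it gives the (S)-hemiester, the pseudo-enantiomer (DHQD)2AQN is used.
- Check of 6: H4, H5 and C20 are all β, as an endo transition state with an E diene requires, and C10 has the configuration of the target.

**Step 1**
Reactants: 1 2-methoxy-6-methylphenol
Product: 2 2-methoxy-6-methyl-1,4-benzoquinone
Conditions: O2 (1 atm), Co(salen) (5 mol%), DMF, 25 °C
Reagents that add atoms: dioxygen O=O
Why: Cobalt–salen-mediated aerobic oxidation of a 2,6-disubstituted phenol; the phenoxyl radical can be oxygenated only at the free para position, which gives the p-quinone.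

**Step 2**
Reactants: 3 (E)-penta-2,4-dienoic acid
Product: 4 (E)-penta-2,4-dien-1-ol
Conditions: LiAlH4, Et2O, 0 → 25 °C; aq. NaOH work-up
Reagents that add atoms: none
Why: Hydride reduction of the carboxylate to the primary alcohol; the conjugated diene is not reduced under these conditions and keeps its E geometry; the volatile dienol is used as a concentrated ether solution.

**Step 3**
Reactants: 4 (E)-penta-2,4-dien-1-ol
Product: 5 (E)-tert-butyldimethyl(penta-2,4-dienyloxy)silane
Conditions: TBSCl, imidazole, CH2Cl2, 0 → 25 °C
Reagents that add atoms: tert-butyldimethylsilyl chloride CC(C)(C)[Si](C)(C)Cl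
Why: Standard silylation of a primary alcohol; the silyl ether is a weak Lewis base and will not compete for the boron catalyst in step 4.

**Step 4**
Reactants: 2 2-methoxy-6-methyl-1,4-benzoquinone; 5 (E)-tert-butyldimethyl(penta-2,4-dienyloxy)silane
Product: 6 (4aR,5R,8aS)-5-(TBS-oxymethyl)-2-methoxy-8a-methyl-4a,5,8,8a-tetrahydronaphthalene-1,4-dione (cis-fused endo adduct; 4β-H 5β-H 10β-CH3 in labdane locants)
Conditions: (R)-o-tolyl-oxazaborolidine [from (R)-α,α-diphenylprolinol and o-tolylboronic acid] (20 mol%), HNTf2 (18 mol%), CH2Cl2, −78 → −40 °C
Reagents that add atoms: none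
Why: The N-protonated oxazaborolidine is a chiral cationic boron Lewis acid that binds the C6 carbonyl oxygen (the more basic vinylogous-ester carbonyl) at the lone pair syn to C5–H and so lowers the LUMO of the C5=C10 alkene; the closest known reaction type is the oxazaborolidinium-catalysed enantioselective Diels–Alder reaction of unsymmetrical 1,4-benzoquinones. Site selectivity comes from the methoxy group, which makes C7=C8 an unreactive vinylogous ester, so only the methyl-bearing alkene reacts. Orientation follows from binding at C6, which makes C10 the β-carbon: the unsubstituted, more nucleophilic diene terminus C1 bonds to C10 and the substituted terminus C4 bonds to the less hindered C5, so electronic and steric preferences agree. Ring A is closed by an intermolecular, concerted but asynchronous suprafacial [4+2] cycloaddition in which C1–C10 forms ahead of C4–C5. C10 is set by the catalyst, whose aryl group covers one face of the bound quinone so that the diene adds to the open face. C5 is set cis to C20 by suprafacial addition to the alkene, and C4 by the endo transition state together with the E geometry of the diene, which places CH2OTBS cis to the C5–C6 bond. Only C10 is carried to the target, so face selectivity is the selectivity that matters most.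

**Step 5**
Reactants: 6 cis-fused endo adduct
Product: 7 (4aS,5R,8aS)-5-(TBS-oxymethyl)-2-methoxy-8a-methyl-4a,5,8,8a-tetrahydronaphthalene-1,4-dione (trans-fused; 5α-H)
Conditions: NaOMe (0.2 equiv), MeOH, 0 → 25 °C
Reagents that add atoms: none
Why: Base-mediated epimerisation through the C5 enolate of the C6 carbonyl under thermodynamic control, expected to favour the trans-fused enedione; C10 is quaternary, C4–H is not acidic and the C9 carbonyl has no α-hydrogen, so only C5 changes.

**Step 6**
Reactants: 8 3-methylglutaric anhydride
Product: 9 (R)-5-methoxy-3-methyl-5-oxopentanoic acid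
Conditions: (DHQ)2AQN (10 mol%), MeOH (10 equiv), Et2O, −40 °C
Reagents that add atoms: methanol CO
Why: Cinchona-alkaloid-catalysed enantioselective methanolysis (desymmetrisation) of a prochiral cyclic anhydride; general-base activation of methanol within the chiral pocket distinguishes the enantiotopic carbonyls and sets the future C13.

**Step 7**
Reactants: 9 (R)-hemiester
Product: 10 methyl (R)-5-hydroxy-3-methylpentanoate
Conditions: BH3·SMe2, THF, 0 → 25 °C; MeOH quench
Reagents that add atoms: none
Why: Borane reduces the carboxylic acid through an acyloxyborane much faster than the ester, so the two chain ends stay differentiated; the hydroxy ester is silylated at once to prevent lactonisation.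

**Step 8**
Reactants: 10 methyl (R)-5-hydroxy-3-methylpentanoate
Product: 11 methyl (R)-5-(TBDPS-oxy)-3-methylpentanoate
Conditions: TBDPSCl, imidazole, CH2Cl2, 25 °C
Reagents that add atoms: tert-butyldiphenylsilyl chloride CC(C)(C)[Si](Cl)(c1ccccc1)c1ccccc1
Why: Standard silylation; TBDPS is chosen for O15 because it withstands the aqueous acid that later removes the TBS group on O19.

**Step 9**
Reactants: 11 methyl (R)-5-(TBDPS-oxy)-3-methylpentanoate
Product: 12 (S)-5-(TBDPS-oxy)-3-methylpentan-1-ol
Conditions: LiBH4, THF/MeOH, 0 → 25 °C
Reagents that add atoms: none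
Why: Borohydride reduction of the ester to the primary alcohol; the silyl ether and the remote stereocentre are untouched (the descriptor changes only through priority).

**Step 10**
Reactants: 12 (S)-5-(TBDPS-oxy)-3-methylpentan-1-ol
Product: 13 (R)-tert-butyl(5-iodo-3-methylpentyloxy)diphenylsilane
Conditions: I2, PPh3, imidazole, CH2Cl2, 0 → 25 °C
Reagents that add atoms: iodine [I][I]
Why: Appel-type iodination; SN2 displacement of the alkoxyphosphonium at a primary carbon, remote from the stereocentre.

**Step 11**
Reactants: 13 (R)-iodide; 7 trans-fused enedione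
Product: 16 9β-hydroxy-8-methoxy-19-(TBS-oxy)-15-(TBDPS-oxy)-17,18-dinorlabda-2,7-dien-6-one (4β-H 5α-H 13S; chain on the α face of C9), via alkyllithium 14 (not isolated), via alkylcerium dichloride 15 (not isolated)
Conditions: 13, t-BuLi (2.1 equiv), Et2O, −78 °C; CeCl3 (anhydrous), THF, −78 °C; then 7, −78 °C; aq. NH4Cl
Reagents that add atoms: none
Why: Iodine–lithium exchange and transmetalation give a weakly basic organocerium that adds 1,2 to the C9 carbonyl, which is non-enolisable and inductively activated by the α-methoxy alkene. The C6 carbonyl is deactivated as a vinylogous ester and shielded on the β face by syn-axial C20 and on the α face by the peri CH2OTBS group. Attack anti to C20 is expected, and the new C9 centre is erased in step 14.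

**Step 12**
Reactants: 16 C9 carbinol
Product: 18 9β-hydroxy-19-(TBS-oxy)-15-(TBDPS-oxy)-17,18-dinorlabda-2,6-dien-8-one, via C6 allylic alcohol 17 (not isolated)
Conditions: i-Bu2AlH (3 equiv), CH2Cl2, −78 °C; then 1 M HCl, THF, 0 °C, brief
Reagents that add atoms: none
Why: Stork–Danheiser transposition: 1,2-reduction of the vinylogous ester carbonyl, then acid hydrolysis of the enol ether with loss of the allylic C6 hydroxyl, moves the carbonyl to C8 and leaves C6=C7. The C6 carbinol centre (expected β-OH from α attack) is transient, and both silyl ethers survive the short cold acid treatment.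

**Step 13**
Reactants: 18 dienone carbinol
Product: 19 9β-hydroxy-19-(TBS-oxy)-15-(TBDPS-oxy)-17,18-dinorlabdan-8-one (5α-H)
Conditions: H2 (1 atm), Pd/C (10 wt%), EtOAc, 25 °C
Reagents that add atoms: none
Why: Heterogeneous hydrogenation saturates the enone alkene C6=C7 and the isolated C2=C3 alkene; no stereocentre is created because C5 is already set, and the ketone, the tertiary alcohol and the silyl ethers are inert in ethyl acetate.

**Step 14**
Reactants: 19 saturated α-ketol
Product: 22 19-hydroxy-15-(TBDPS-oxy)-17,18-dinorlabdan-8-one (5α-H 9α-H; chain 9β), via samarium enolate 20 (not isolated), via silyl-protected ketone 21 (not isolated)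
Conditions: SmI2 (4 equiv), THF/HMPA, MeOH, −78 → 0 °C; then 2 M HCl, THF, 25 °C
Reagents that add atoms: none
Why: Reductive cleavage of an α-hydroxy ketone by SmI2: two single-electron transfers to the C8 carbonyl expel the C9 hydroxide and leave a trivalent samarium enolate. Protonation on the α face, opposite C20, and acid equilibration place the chain equatorial (9β), which sets C9. The same aqueous acid removes the primary TBS group and leaves the much more acid-stable TBDPS ether.

**Step 15**
Reactants: 22 hydroxy ketone
Product: 23 15-(TBDPS-oxy)-18-norlabd-8(17)-en-19-ol (4β-H)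
Conditions: Ph3PCH3Br, KOt-Bu (excess), toluene, 0 → 80 °C
Reagents that add atoms: methyltriphenylphosphonium bromide C[P+](c1ccccc1)(c1ccccc1)c1ccccc1.[Br-]
Why: Wittig methylenation of the C8 ketone with excess ylide (the free alcohol is carried as its alkoxide); C9 is already in its thermodynamic configuration, so the basic medium cannot erode it, and after this step it is no longer epimerisable.

**Step 16**
Reactants: 23 alkenol
Product: 24 15-(TBDPS-oxy)-18-norlabd-8(17)-en-19-oic acid (4β-H; carboxyl equatorial)
Conditions: TEMPO (20 mol%), PhI(OAc)2 (2.5 equiv), MeCN/H2O, 25 °C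
Reagents that add atoms: water O
Why: Oxoammonium-mediated oxidation of the primary alcohol through the aldehyde hydrate to the acid; the alkene and the silyl ether are inert, and the configuration at C4 is irrelevant because it is reset in step 17.

**Step 17**
Reactants: 24 C4–H acid
Product: 26 15-(TBDPS-oxy)labd-8(17)-en-19-oic acid (4S 5R 9S 10R 13S), via dilithium enediolate 25 (not isolated)
Conditions: LiN(i-Pr)2 (2.5 equiv), THF/DMPU, 0 → 40 °C; MeI, 0 → 25 °C; aq. HCl work-up
Reagents that add atoms: iodomethane CI
Why: α-Alkylation of a carboxylic acid dianion: the exocyclic C4 enediolate is planar and takes iodomethane on the α (equatorial) face, away from syn-axial C20. The new methyl is therefore C18 and the carboxyl ends axial as C19, which sets C4 and gives the free acid without an ester to cleave.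

**Step 18**
Reactants: 26 silyl ether acid
Product: 27 15-hydroxylabd-8(17)-en-19-oic acid (imbricatolic acid)
Conditions: Bu4NF (3 equiv), THF, 25 °C; pH 4 work-up
Reagents that add atoms: none
Why: Fluoride cleavage of the silyl ether; the carboxylate and the exocyclic alkene do not react.

**Step 19**
Reactants: 27 hydroxy acid
Product: 28 15-formyloxylabd-8(17)-en-19-oic acid (target; 4S 5R 9S 10R 13S)
Conditions: HCO2H/Ac2O (premixed, 50 °C), pyridine, CH2Cl2, 0 °C; water work-up
Reagents that add atoms: acetic formic anhydride CC(=O)OC=O
Why: Formyl transfer from the mixed anhydride to the unhindered primary alcohol, the formyl carbon being far more electrophilic than the acetyl carbon; the hindered tertiary acid can at most form a mixed anhydride that reverts on aqueous work-up. The step is last because the formate is the most labile group.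

**Compound list**

1 | 2-methoxy-6-methylphenol | COc1cccc(C)c1O | starting material
2 | 2-methoxy-6-methyl-1,4-benzoquinone | COC1=CC(=O)C=C(C)C1=O | intermediate
3 | (E)-penta-2,4-dienoic acid | C=C/C=C/C(=O)O | starting material
4 | (E)-penta-2,4-dien-1-ol | C=C/C=C/CO | intermediate
5 | (E)-tert-butyldimethyl(penta-2,4-dienyloxy)silane | C=C/C=C/CO[Si](C)(C)C(C)(C)C | intermediate
6 | (4aR,5R,8aS)-5-(TBS-oxymethyl)-2-methoxy-8a-methyl-4a,5,8,8a-tetrahydronaphthalene-1,4-dione, cis-fused endo adduct | COC1=CC(=O)[C@H]2[C@](C)(CC=C[C@H]2CO[Si](C)(C)C(C)(C)C)C1=O | intermediate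
7 | (4aS,5R,8aS)-5-(TBS-oxymethyl)-2-methoxy-8a-methyl-4a,5,8,8a-tetrahydronaphthalene-1,4-dione, trans-fused | COC1=CC(=O)[C@@H]2[C@](C)(CC=C[C@H]2CO[Si](C)(C)C(C)(C)C)C1=O | intermediate
8 | 3-methylglutaric anhydride | CC1CC(=O)OC(=O)C1 | starting material
9 | (R)-5-methoxy-3-methyl-5-oxopentanoic acid | COC(=O)C[C@H](C)CC(=O)O | intermediate
10 | methyl (R)-5-hydroxy-3-methylpentanoate | COC(=O)C[C@H](C)CCO | intermediate
11 | methyl (R)-5-(TBDPS-oxy)-3-methylpentanoate | COC(=O)C[C@H](C)CCO[Si](c1ccccc1)(c1ccccc1)C(C)(C)C | intermediate
12 | (S)-5-(TBDPS-oxy)-3-methylpentan-1-ol | OCC[C@H](C)CCO[Si](c1ccccc1)(c1ccccc1)C(C)(C)C | intermediate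
13 | (R)-tert-butyl(5-iodo-3-methylpentyloxy)diphenylsilane | ICC[C@H](C)CCO[Si](c1ccccc1)(c1ccccc1)C(C)(C)C | intermediate
14 | (S)-5-(TBDPS-oxy)-3-methylpentyllithium | [Li]CC[C@H](C)CCO[Si](c1ccccc1)(c1ccccc1)C(C)(C)C | intermediate
15 | (R)-5-(TBDPS-oxy)-3-methylpentylcerium dichloride | Cl[Ce](Cl)CC[C@H](C)CCO[Si](c1ccccc1)(c1ccccc1)C(C)(C)C | intermediate
16 | 9β-hydroxy-8-methoxy-19-(TBS-oxy)-15-(TBDPS-oxy)-17,18-dinorlabda-2,7-dien-6-one | COC1=CC(=O)[C@@H]2[C@](C)(CC=C[C@H]2CO[Si](C)(C)C(C)(C)C)[C@]1(O)CC[C@H](C)CCO[Si](c3ccccc3)(c3ccccc3)C(C)(C)C | intermediate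
17 | 8-methoxy-19-(TBS-oxy)-15-(TBDPS-oxy)-17,18-dinorlabda-2,7-diene-6β,9β-diol | COC1=C[C@@H](O)[C@@H]2[C@](C)(CC=C[C@H]2CO[Si](C)(C)C(C)(C)C)[C@]1(O)CC[C@H](C)CCO[Si](c3ccccc3)(c3ccccc3)C(C)(C)C | intermediate
18 | 9β-hydroxy-19-(TBS-oxy)-15-(TBDPS-oxy)-17,18-dinorlabda-2,6-dien-8-one | O=C1C=C[C@@H]2[C@](C)(CC=C[C@H]2CO[Si](C)(C)C(C)(C)C)[C@]1(O)CC[C@H](C)CCO[Si](c3ccccc3)(c3ccccc3)C(C)(C)C | intermediate
19 | 9β-hydroxy-19-(TBS-oxy)-15-(TBDPS-oxy)-17,18-dinorlabdan-8-one | O=C1CC[C@@H]2[C@](C)(CCC[C@H]2CO[Si](C)(C)C(C)(C)C)[C@]1(O)CC[C@H](C)CCO[Si](c3ccccc3)(c3ccccc3)C(C)(C)C | intermediate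
20 | diiodosamarium 8(9)-enolate of 21 | I[Sm](I)OC1=C(CC[C@H](C)CCO[Si](c3ccccc3)(c3ccccc3)C(C)(C)C)[C@@]2(C)CCC[C@@H](CO[Si](C)(C)C(C)(C)C)[C@@H]2CC1 | intermediate
21 | 19-(TBS-oxy)-15-(TBDPS-oxy)-17,18-dinorlabdan-8-one (9α-H) | O=C1CC[C@@H]2[C@](C)(CCC[C@H]2CO[Si](C)(C)C(C)(C)C)[C@H]1CC[C@H](C)CCO[Si](c3ccccc3)(c3ccccc3)C(C)(C)C | intermediate
22 | 19-hydroxy-15-(TBDPS-oxy)-17,18-dinorlabdan-8-one | O=C1CC[C@@H]2[C@](C)(CCC[C@H]2CO)[C@H]1CC[C@H](C)CCO[Si](c3ccccc3)(c3ccccc3)C(C)(C)C | intermediate
23 | 15-(TBDPS-oxy)-18-norlabd-8(17)-en-19-ol | C=C1CC[C@@H]2[C@](C)(CCC[C@H]2CO)[C@H]1CC[C@H](C)CCO[Si](c3ccccc3)(c3ccccc3)C(C)(C)C | intermediate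
24 | 15-(TBDPS-oxy)-18-norlabd-8(17)-en-19-oic acid | C=C1CC[C@@H]2[C@](C)(CCC[C@H]2C(=O)O)[C@H]1CC[C@H](C)CCO[Si](c3ccccc3)(c3ccccc3)C(C)(C)C | intermediate
25 | dilithium enediolate of 24 (C4=C19) | C=C1CC[C@@H]2[C@](C)(CCCC2=C(O[Li])O[Li])[C@H]1CC[C@H](C)CCO[Si](c3ccccc3)(c3ccccc3)C(C)(C)C | intermediate
26 | 15-(TBDPS-oxy)labd-8(17)-en-19-oic acid | C=C1CC[C@@H]2[C@](C)(CCC[C@]2(C)C(=O)O)[C@H]1CC[C@H](C)CCO[Si](c3ccccc3)(c3ccccc3)C(C)(C)C | intermediate
27 | 15-hydroxylabd-8(17)-en-19-oic acid | C=C1CC[C@@H]2[C@](C)(CCC[C@]2(C)C(=O)O)[C@H]1CC[C@H](C)CCO | intermediate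
28 | 15-formyloxylabd-8(17)-en-19-oic acid (4S,5R,9S,10R,13S) | C=C1CC[C@@H]2[C@](C)(CCC[C@]2(C)C(=O)O)[C@H]1CC[C@H](C)CCOC=O | target

**Step count and least certain steps**

Total: 19 steps. Longest linear sequence: 14 steps (8 to 28, steps 6–19). The main line after the key step takes 10 steps.

**Step 4 (key step).** The diene is only weakly nucleophilic and the dienophile alkene is trisubstituted, so the cycloaddition may be slow at the temperatures where the cationic catalyst is selective. Warming would let an uncatalysed or proton-catalysed background reaction erode the face selectivity, and the diene could polymerise. Fallback, setting out from 2 and 5 and coming back at 6: the cycloaddition is run without chiral control (BF3·OEt2 in CH2Cl2 at −78 °C, or toluene at 80 °C). The substrate alone should still direct site, orientation and endo addition, giving 6 together with the mirror-image adduct F1. Preparative chromatography on a chiral stationary phase would then return enantiopure 6.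

**Step 5.** The equilibrium may stop short of the trans fusion, because in the trans isomer the pseudo-equatorial CH2OTBS group on C4 lies peri to the C6 carbonyl and the two flattened rings reduce the usual trans preference. Fallback, setting out from 6 and coming back at 19: C5 is made trigonal and then set by hydrogenation instead of by equilibration.
- KN(SiMe3)2 and PhNTf2 (THF, −78 °C) convert the C6 carbonyl into the dienyl triflate F2.
- Reagent 15 adds to the only remaining carbonyl to give the C9 carbinol F3.
- Pd(OAc)2/PPh3 with HCO2H and Et3N (DMF, 60 °C) replaces the triflate by hydrogen to give the dienol ether F4.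
- Cold aqueous oxalic acid hydrolyses it with kinetic protonation at C7 to the β,γ-unsaturated ketone F5.
- Hydrogenation over Pd/C should add to C5=C6 from the α face, away from C20, and saturate C2=C3 as well, which gives 19.

**Step 11.** The organometallic may abstract the C5 proton, or add at C6, faster than it reaches the neopentyl-type C9 carbonyl, which would leave the addition incomplete or unselective. Fallback, setting out from 7 and coming back at 16: LiN(SiMe3)2 and Me3SiCl (THF, −78 °C) mask C6 as the silyl dienol ether F6. Reagent 15 then has only C9 to attack and gives the carbinol F7. K2CO3 in MeOH cleaves the enol silyl ether and equilibrates C5 as in step 5, returning 16.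

**Step 14.** Simple reduction of the ketyl to an alcohol may outrun C–O cleavage, because the C9–O bond is equatorial and poorly aligned with the carbonyl π system and hydroxide is a modest leaving group. Fallback, setting out from 18 and coming back at 22: SOCl2 with pyridine (CH2Cl2, 0 °C) eliminates the tertiary hydroxyl toward C11, the only position with β-hydrogens, to give the cross-conjugated dienone F8. Hydrogen over Pd/C reduces C9=C11, C6=C7 and C2=C3 in one operation, delivering hydrogen to C9 from the α face, and gives 21. The dilute HCl treatment of step 14 then gives 22.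

**Step 17.** Enediolate formation may be incomplete, since the C4 hydrogen is axial and syn to C20, and facial discrimination or C- versus O-methylation may be inadequate. Fallback, setting out from 24 and coming back at 26: Me3SiCHN2 in MeOH/toluene gives the methyl ester F9. LiN(i-Pr)2 then MeI (THF, −78 °C) methylates the ester enolate on the equatorial face to the quaternary methyl ester F10. The hindered axial ester is cleaved by SN2 attack of LiSPr on the O-methyl group in HMPA, which touches neither the alkene nor the silyl ether, and gives 26.

## Further compounds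

F1 | step 4 | (4aS,5S,8aR)-5-(TBS-oxymethyl)-2-methoxy-8a-methyl-4a,5,8,8a-tetrahydronaphthalene-1,4-dione, mirror image of 6 | COC1=CC(=O)[C@@H]2[C@@](C)(CC=C[C@@H]2CO[Si](C)(C)C(C)(C)C)C1=O
F2 | step 5 | 8-methoxy-9-oxo-19-(TBS-oxy)-11,12,13,14,15,16,17,18-octanorlabda-2,5,7-trien-6-yl trifluoromethanesulfonate | COC1=CC(OS(=O)(=O)C(F)(F)F)=C2[C@](C)(CC=C[C@H]2CO[Si](C)(C)C(C)(C)C)C1=O
F3 | step 5 | 9β-hydroxy-8-methoxy-19-(TBS-oxy)-15-(TBDPS-oxy)-17,18-dinorlabda-2,5,7-trien-6-yl trifluoromethanesulfonate | COC1=CC(OS(=O)(=O)C(F)(F)F)=C2[C@](C)(CC=C[C@H]2CO[Si](C)(C)C(C)(C)C)[C@]1(O)CC[C@H](C)CCO[Si](c3ccccc3)(c3ccccc3)C(C)(C)C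
F4 | step 5 | 8-methoxy-19-(TBS-oxy)-15-(TBDPS-oxy)-17,18-dinorlabda-2,5,7-trien-9β-ol | COC1=CC=C2[C@](C)(CC=C[C@H]2CO[Si](C)(C)C(C)(C)C)[C@]1(O)CC[C@H](C)CCO[Si](c3ccccc3)(c3ccccc3)C(C)(C)C
F5 | step 5 | 9β-hydroxy-19-(TBS-oxy)-15-(TBDPS-oxy)-17,18-dinorlabda-2,5-dien-8-one | O=C1CC=C2[C@](C)(CC=C[C@H]2CO[Si](C)(C)C(C)(C)C)[C@]1(O)CC[C@H](C)CCO[Si](c3ccccc3)(c3ccccc3)C(C)(C)C
F6 | step 11 | 8-methoxy-6-(trimethylsilyloxy)-19-(TBS-oxy)-11,12,13,14,15,16,17,18-octanorlabda-2,5,7-trien-9-one | COC1=CC(O[Si](C)(C)C)=C2[C@](C)(CC=C[C@H]2CO[Si](C)(C)C(C)(C)C)C1=O
F7 | step 11 | 8-methoxy-6-(trimethylsilyloxy)-19-(TBS-oxy)-15-(TBDPS-oxy)-17,18-dinorlabda-2,5,7-trien-9β-ol | COC1=CC(O[Si](C)(C)C)=C2[C@](C)(CC=C[C@H]2CO[Si](C)(C)C(C)(C)C)[C@]1(O)CC[C@H](C)CCO[Si](c3ccccc3)(c3ccccc3)C(C)(C)C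
F8 | step 14 | 19-(TBS-oxy)-15-(TBDPS-oxy)-17,18-dinorlabda-2,6,9(11)-trien-8-one (C9=C11 geometry not controlled) | O=C1C=C[C@@H]2[C@](C)(CC=C[C@H]2CO[Si](C)(C)C(C)(C)C)C1=CC[C@H](C)CCO[Si](c3ccccc3)(c3ccccc3)C(C)(C)C
F9 | step 17 | methyl 15-(TBDPS-oxy)-18-norlabd-8(17)-en-19-oate | C=C1CC[C@@H]2[C@](C)(CCC[C@H]2C(=O)OC)[C@H]1CC[C@H](C)CCO[Si](c3ccccc3)(c3ccccc3)C(C)(C)C
F10 | step 17 | methyl 15-(TBDPS-oxy)labd-8(17)-en-19-oate | C=C1CC[C@@H]2[C@](C)(CCC[C@]2(C)C(=O)OC)[C@H]1CC[C@H](C)CCO[Si](c3ccccc3)(c3ccccc3)C(C)(C)C
A1 | alternative 1 | 19-[(bromomethyl)dimethylsilyloxy]-15-(4-methoxybenzyloxy)-20-norlabd-9-en-8-one | O=C1CC[C@@H]2C(CCC[C@]2(C)CO[Si](C)(C)CBr)=C1CC[C@H](C)CCOCc3ccc(OC)cc3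
A2 | alternative 1 | trans-decalone with C19–O–Si–C20 bridge | O=C1CC[C@@H]2[C@](C3)(CCC[C@]2(C)CO[Si]3(C)C)[C@H]1CC[C@H](C)CCOCc4ccc(OC)cc4
A3 | alternative 2 | methyl (S)-1,3-dimethyl-4-oxocyclohex-2-ene-1-carboxylate | CC1=C[C@@](C)(C(=O)OC)CCC1=O
A4 | alternative 2 | 1,2-bis(trimethylsilyloxy)cyclobutene | C[Si](C)(C)OC1=C(O[Si](C)(C)C)CC1
A5 | alternative 2 | cis-anti-cis photoadduct with C6–C9 bis-silyloxy central bond | C1C[C@@]3(O[Si](C)(C)C)[C@H]2[C@](C)(C(=O)CC[C@]2(C)C(=O)OC)[C@@]13O[Si](C)(C)C
A6 | alternative 3 | ten-membered diene: methyl 8α-(TBS-oxy)-15-(TBDPS-oxy)-5,10-seco-17,18-dinorlabda-4,10(20)-dien-19-oate (C3 and C6 cis on C4=C5) | C=C1CCC/C(C(=O)OC)=C\CC[C@@H](O[Si](C)(C)C(C)(C)C)[C@@H]1CC[C@H](C)CCO[Si](c2ccccc2)(c2ccccc2)C(C)(C)C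
A7 | alternative 3 | trans-decalin with C20 methyl, equatorial C4–H ester and C8 silyl ether | [C@@H]1(O[Si](C)(C)C(C)(C)C)CC[C@@H]2[C@](C)(CCC[C@H]2C(=O)OC)[C@H]1CC[C@H](C)CCO[Si](c3ccccc3)(c3ccccc3)C(C)(C)C
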